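The runs are simulated with made-up constants.

| flask | first end groups | second end groups | remark | time |
|---|---|---|---|---|
| Wednesday's | 0.025 M (fed, over 5.0 h) | 0.045 M | run made earlier |  |
| Tuesday's | 0.038 M (fed, over 5.0 h) | 0.045 M | run made earlier |  |
| Friday's | 0.050 M (fed, over 5.0 h) | 0.022 M | run made earlier |  |
| elm | 0.050 M | 0.0450 M | everything together at the start | 1.2 h |
| oak | 0.050 M (fed, over 5.0 h) | 0.0450 M |  | 5.0 h |

| run | time / h | links / % | side product / % |
|---|---|---|---|
| Wednesday's | 0.250 | 0.8 | 0 |
| Wednesday's | 0.500 | 5.1 | 0 |
| Wednesday's | 1.33 | 14.9 | 0 |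
| Wednesday's | 3.00 | 38.2 | 3.9 |
| Tuesday's | 0.250 | 0.7 | 0 |
| Tuesday's | 0.500 | 2.9 | 0 |
| Tuesday's | 1.33 | 13.9 | 0.2 |
| Tuesday's | 3.00 | 34.9 | 5.2 |
| Friday's | 0.417 | 1.0 | 0.1 |
| Friday's | 1.00 | 6.3 | 0 |
| Friday's | 2.00 | 15.5 | 1.3 |
| Friday's | 3.00 | 21.3 | 2.7 |

(standard deviation of a reading: 1 percentage point)

1. the winner by share of links in all that became links or side product; "neither" if no more than 2 percentage points parts them (elm / oak / neither)
2. share of links in all that became links or side product, elm
3. share of links in all that became links or side product, oak

- the numbers in the tables scatter with a standard deviation of 1 percentage point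
- percentages count the whole charge, also what has not yet gone in

Side product is slow to show, so this note for the bench reckons what each hour of standing costs.

1. I define the wear constant as the rate of side product divided by the square of the links concentration. Links climb nearly straight in the runs, so dividing that rate by the climb removes time: side product over links equals wear constant times links times clock time over 3. The runs at 3.00 h give 10.7 M⁻¹ h⁻¹, 11.2 M⁻¹ h⁻¹ and 11.9 M⁻¹ h⁻¹, mean 11.3 M⁻¹ h⁻¹.

2. Oak, fed steadily, should reach about 0.0221 M of links at Tuesday's pace, so I expect a selectivity of 70.7%.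

3. Elm, charged at once, I assume turns into links the share of what had gone in that Tuesday's run had turned at 3.00 h, which makes 0.0291 M of links in elm. A straight climb to that amount gives elm 88.4%, and standing there throughout gives 71.8%, which is still above my oak figure.

4. Don't leave elm past 1.2 h: at those links, I reckon side product grows at 9.57 mM h⁻¹.

The forecast says elm, with 81% for elm and 62% for oak, which is lower than my oak figure, and it reasons that “slow feed means long hold time”.

The flask gives elm: 84.3% for elm and 69.3% for oak.

    first end groups + second end groups ⇌ links + released group (K = 1.10, k = 40.0 M⁻¹ h⁻¹)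
    links + released group → side product (k = 9.70 M⁻¹ h⁻¹)

In elm, links stand at 40.9% at 0.600 h and 42.5% at 1.20 h, and the wear constant on their mean adds 5.89% of the charge as side product, giving 8.57% against the simulated 7.93%. In the neighbour, elm left until 2.0 h, links end at 39.7%, and the same sum adds 7.63%, giving 15.6%. That neighbour holds 14.5% of side product, and its share of links is 73.2%.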